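At −20 °C, after 4.0 h, which of these flasks holds the most Q?

common to all: temperature −20 °C

| run | J | X | remark | time |
|---|---|---|---|---|
| south-west | 22 mM | 0.90 equiv | run made earlier |  |
| Friday's | 20 mM | 2.70 equiv |  | 4.0 h |
| Tuesday's | 60 mM | 2.70 equiv |  | 4.0 h |
| Wednesday's | 60 mM | 0.900 equiv |  | 4.0 h |
| Sunday's | 20 mM | 0.900 equiv |  | 4.0 h |

- south-west (time / min: Q / %, J / %): 6.00: 0, 29; 12.0: 7, 8; 25.0: 23, 1; 40.0: 35, 1; 80.0: 53, 0

(readings scatter by 1.5 percentage points)

- all flasks from highest to lowest amount of Q, in percent of the J charged, at 4.0 h (Friday's / Tuesday's / Wednesday's / Sunday's)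
- the amount of Q, in percent of the J charged of the flask you put first, at 4.0 h
- the amount of Q, in percent of the J charged of the flask you put last, at 4.0 h

- the earlier runs were read with a standard deviation of 1.5 percentage points
- a reading or a percentage of Q counts all its forms, free or not
- a reading of J is of its free form alone

In the south-west run free J is down to 1% at 25.0 min while Q stands at 23%, so J passes through an unseen intermediate, and I let that intermediate meet X, the limiting reagent at 0.90 equiv, to give Q.

How fast do the two meet? Let y be the fraction turned into Q and r the equivalents of X. The second-order rate law then integrates so that ln((1 − y)/(r − y)) climbs linearly in time, with slope (1 − r)k[J]. The readings at 40.0 min and 80.0 min give 8.20 × 10⁻⁴ /mM/min, a reading with their scatter, and this k is my pairing constant.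

What does k give at 0.900 equiv? The same line gives me 74.5% for Sunday's and 86.2% for Wednesday's, which is higher at its higher [J].

Do the flasks with 2.70 equiv finish? Late on, the excess partner makes the step pseudo-first-order, with an intermediate half-life of 24.9 min in Friday's and 8.29 min in Tuesday's, both shorter than 4.0 h. So I put both on top, and k does not rank them.

The forecast reads Tuesday's > Friday's > Wednesday's > Sunday's, with 99% and 74%: “The order of the 2.7 equiv flasks is marginal.”

The flasks give Friday's > Tuesday's > Wednesday's > Sunday's, with 96.5% for Friday's, 89.1% for Tuesday's and 76.3% for Sunday's.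

    J → G (k = 0.00327 /s, Ea = 80.0 kJ/mol)
    X → E (k = 0.00162 /s, Ea = 71.0 kJ/mol)
    X + Q → L (k = 0.00243 /M/s, Ea = 42.0 kJ/mol)
    G + E → Q (k = 0.0180 /M/s, Ea = 52.0 kJ/mol)
    J + G → Z (k = 0.00513 /M/s, Ea = 53.0 kJ/mol)
    J + Q ⇌ D, settled at all times (K = 450 /M, ΔH = −18.0 kJ/mol)
    (constants at −20 °C)

The intermediate is G and its partner is E, which is made from X. With my k, Friday's E of 34.3 mM puts the half-life of G near 24.6 min, an estimate with the scatter of k, and at 4.00 h G stands at 0.0704%. In Friday's, X goes to E with a half-life of 0.12 h, shorter than the 1.5 h of free Q under X + Q → L at the charged concentrations. The using up of X is the main reason for Friday's yield: without it, Q ends at 18.4% instead of 96.5%. Where the forecast and the flasks part, Tuesday's holds twice the Z of Friday's, 5.10% against 2.50%. In Friday's neighbour with 11.0 equiv of X, k gives a half-life of 4.23 min; that neighbour ends with G at 0.0112%, Q at 91.3% and L at 6.91%.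

(The runs were computed for an exercise, and the scatter is random.)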